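**Assumptions (one line each).** The SMILES is read as a trans-fused (3S,5aS,6S,7S,9aS)-perhydro-1-benzoxepine joined through CH2CH2 to a cis-fused (4aR,8S,8aS)-hydroxy-decalenone. In Step 1 the catalyst enantiomer that gives (4aR,8aS)-3 is used (taken to be the (S)-catalyst). In Step 9 an (S)-selective P450-BM3 variant is taken from a variant screen.

## Retrosynthetic overview

1. Last C–C bond: linker CH2 to the enone β-carbon, by adding the left-half alkylcerium (from iodide 25) to bicyclic 2-methyl-enone 10, then Babler–Dauben oxidative transposition.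
2. Right half: ring B is purchased (4,4-dimethylcyclohexenone); ring A and the cis ring fusion come from a catalytic asymmetric Diels–Alder with isoprene; then allylic oxidation, and the tertiary carbinol by convex-face epoxidation and hydride opening.
3. Left half: oxepane first, then cyclohexane, both in one epoxide-opening oxa/carbacyclisation cascade of a diepoxy silyl enol ether.
4. The two epoxides come from (E)-geranylacetone: terminal one by a P450 monooxygenase, internal one by Shi epoxidation.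
5. The left-half tertiary carbinol comes from methylenation, α-face epoxidation and LiAlH4.

## Right half (Steps 1–8)

**Step 1**
Reactants: 1 4,4-dimethylcyclohex-2-en-1-one; 2 isoprene
Product: 3 (4aR,8aS)-4,4,6-trimethyl-3,4,4a,5,8,8a-hexahydronaphthalen-1(2H)-one (cis-fused)
Conditions: (S)-o-tolyl-oxazaborolidine·AlBr3 (20 mol %), isoprene (5 eq), CH2Cl2, −40 → −20 °C; cold Et3N quench
Reagents that add atoms: none
Why: Chiral oxazaborolidinium-catalysed Diels–Alder: suprafacial addition gives the cis ring fusion, isoprene adds "para" (6-methyl), and catalyst face control sets both ring-fusion centres.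

**Step 2**
Reactants: 3
Product: 4 (4aR,8aS)-5-hydroxy-4,4,6-trimethyl-3,4,4a,5,8,8a-hexahydronaphthalen-1(2H)-one (C5 epimers)
Conditions: SeO2 (0.5 eq), t-BuOOH, CH2Cl2, rt
Reagents that add atoms: tert-butyl hydroperoxide CC(C)(C)OO (O source; SeO2 O=[Se]=O catalytic)
Why: SeO2 allylic oxidation (ene then [2,3]-shift) hydroxylates the ring CH2 on the more substituted olefin carbon (CH2 > CH3) without moving the double bond; the carbinol configuration is irrelevant.

**Step 3**
Reactants: 4
Product: 5 (4aR,8aS)-4,4,6-trimethyl-3,4,4a,8a-tetrahydronaphthalene-1,5(2H,8H)-dione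
Conditions: Dess–Martin periodinane, NaHCO3, CH2Cl2, 0 °C
Reagents that add atoms: none
Why: Neutral Dess–Martin oxidation of the allylic alcohol gives the 2-methyl-enone without epimerising either ring-fusion centre.

**Step 4**
Reactants: 5
Product: 6 (4aS,8aR)-2,8,8-trimethyl-5-methylidene-4a,5,6,7,8,8a-hexahydronaphthalen-1(4H)-one
Conditions: Zn, CH2Br2, TiCl4, THF/CH2Cl2, 0 °C → rt
Reagents that add atoms: dibromomethane BrCBr
Why: Lombardo methylenation is non-basic and takes the saturated ketone in preference to the hindered conjugated one, so the adjacent ring-fusion centre is locked without epimerisation.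

**Step 5**
Reactants: 6
Product: 7 spiro-epoxide of 6, (2S,4a'S,8a'R)-2',8',8'-trimethyl-4',4a',6',7',8',8a'-hexahydro-1'H-spiro[oxirane-2,5'-naphthalen]-1'-one, epoxide O syn to the ring-fusion hydrogens
Conditions: mCPBA, NaHCO3, CH2Cl2, 0 °C
Reagents that add atoms: mCPBA O=C(OO)c1cccc(Cl)c1
Why: Prilezhaev epoxidation of the 1,1-disubstituted alkene only (the enone C=C is inert), from the convex face anti to the ring-A carbons.

**Step 6**
Reactants: 7
Product: 8 (4aS,5S,8aR)-2,5,8,8-tetramethyl-1,4,4a,5,6,7,8,8a-octahydronaphthalene-1,5-diol (C1 epimers)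
Conditions: LiAlH4, THF, 0 °C → 50 °C
Reagents that add atoms: none (hydride only)
Why: Hydride opens the epoxide at its CH2 terminus (SN2), giving the tertiary alcohol with OH on the ring-fusion-H face; the enone carbonyl is reduced 1,2 in the same pot.

**Step 7**
Reactants: 8
Product: 9 (4aS,5S,8aR)-5-hydroxy-2,5,8,8-tetramethyl-4a,5,6,7,8,8a-hexahydronaphthalen-1(4H)-one
Conditions: Dess–Martin periodinane, NaHCO3, CH2Cl2, 0 °C
Reagents that add atoms: none
Why: Only the secondary allylic alcohol can be oxidised, which restores the enone.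

**Step 8**
Reactants: 9
Product: 10 5-O-triethylsilyl ether of 9
Conditions: TESOTf, 2,6-lutidine, CH2Cl2, −78 °C
Reagents that add atoms: TESOTf CC[Si](CC)(CC)OS(=O)(=O)C(F)(F)F
Why: Silyl triflate silylation masks the tertiary alcohol so it neither quenches the organometallic in Step 22 nor reacts with Cr(VI) in Step 23.

## Left half (Steps 9–21)

**Step 9**
Reactants: 11 (E)-geranylacetone, (5E)-6,10-dimethylundeca-5,9-dien-2-one
Product: 12 (5E,9S)-9,10-epoxy-6,10-dimethylundec-5-en-2-one
Conditions: cytochrome P450 monooxygenase (P450-BM3 F87V-type variant), NADP+, glucose/glucose dehydrogenase, air, KPi pH 7.5, 25 °C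
Reagents that add atoms: dioxygen O=O
Why: Enzymatic asymmetric epoxidation, regiospecific for the terminal trisubstituted olefin, sets the (S)-epoxide that becomes the oxepane carbinol.

**Step 10**
Reactants: 12
Product: 13 (5S,6S,9S)-5,6:9,10-diepoxy-6,10-dimethylundecan-2-one
Conditions: ent-Shi ketone (L-fructose-derived, 30 mol %), Oxone, K2CO3, Bu4NHSO4, MeCN/DMM/buffer pH 10.5, 0 °C
Reagents that add atoms: Oxone (KHSO5) OOS(=O)(=O)[O-].[K+]
Why: Shi epoxidation (dioxirane, spiro transition state) of the (E)-trisubstituted olefin gives the (5S,6S)-epoxide under reagent control.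

**Step 11**
Reactants: 13; 14 2-(benzyloxy)acetaldehyde
Product: 15 (7S,8S,11S)-1-(benzyloxy)-7,8:11,12-diepoxy-2-hydroxy-8,12-dimethyltridecan-4-one (C2 epimers)
Conditions: LDA, THF, −78 °C; then 14
Reagents that add atoms: none beyond 14
Why: Kinetic deprotonation of the methyl ketone on the CH3 side and aldol addition; the epoxides survive at −78 °C and the new carbinol is removed in the next step.

**Step 12**
Reactants: 15
Product: 16 (2E,7S,8S,11S)-1-(benzyloxy)-7,8:11,12-diepoxy-8,12-dimethyltridec-2-en-4-one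
Conditions: MsCl, Et3N, CH2Cl2, 0 °C → rt
Reagents that add atoms: none
Why: Mesylation and E1cB elimination give the (E)-enone.

**Step 13**
Reactants: 16
Product: 17 (3Z,7S,8S,11S)-1-(benzyloxy)-7,8:11,12-diepoxy-8,12-dimethyl-4-(triethylsilyloxy)tridec-3-ene
Conditions: Et3SiH, RhCl(PPh3)3 (2 mol %), PhH, 50 °C
Reagents that add atoms: triethylsilane CC[SiH](CC)CC
Why: Rh-catalysed 1,4-hydrosilylation places the silyl enol ether double bond on the side-chain carbon, a regiochemistry that direct enolisation cannot give.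

**Step 14**
Reactants: 17
Product: 18 (3S,5aS,6S,9aS)-6-[2-(benzyloxy)ethyl]-3-hydroxy-2,2,5a-trimethyloctahydro-1-benzoxepin-7(2H)-one (trans-fused)
Conditions: TMSOTf, 2,6-di-tert-butyl-4-methylpyridine, CH2Cl2, −78 °C; then TBAF, THF, 0 °C
Reagents that add atoms: none (TMS is removed on work-up)
Why: Epoxide-opening oxa/carbacyclisation cascade: the internal epoxide oxygen opens the silyl-activated terminal epoxide at its tertiary carbon (oxepane, C3 retained), then the silyl enol ether opens the epoxonium anti at its tertiary carbon through a chair (inversion at C5a, retention at C9a, trans fusion); C6 equilibrates to the equatorial side chain.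

**Step 15**
Reactants: 18
Product: 19 3-O-TBS ether of 18
Conditions: TBSOTf, 2,6-lutidine, CH2Cl2, −78 °C
Reagents that add atoms: TBSOTf CC(C)(C)[Si](C)(C)OS(=O)(=O)C(F)(F)F
Why: Silyl protection of the hindered secondary alcohol for the ylide, peracid, hydride and organolithium steps.

**Step 16**
Reactants: 19
Product: 20 (3S,5aS,6R,9aS)-6-[2-(benzyloxy)ethyl]-3-(TBS-oxy)-2,2,5a-trimethyl-7-methylidenedecahydro-1-benzoxepine
Conditions: Ph3PCH3Br, KOtBu, toluene, 80 °C
Reagents that add atoms: methyltriphenylphosphonium bromide C[P+](c1ccccc1)(c1ccccc1)c1ccccc1.[Br-]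
Why: Wittig methylenation; C6 is already in its thermodynamic equatorial configuration, so the basic ylide cannot erode it.

**Step 17**
Reactants: 20
Product: 21 7-spiro-epoxide of 20, epoxide O on the α-face (anti to the 5a-methyl)
Conditions: mCPBA, NaHCO3, CH2Cl2, 0 °C
Reagents that add atoms: mCPBA O=C(OO)c1cccc(Cl)c1
Why: Prilezhaev epoxidation from the equatorial α-face, because the axial angular methyl blocks the β-face (1,3-diaxial).

**Step 18**
Reactants: 21
Product: 22 (3S,5aS,6S,7S,9aS)-6-[2-(benzyloxy)ethyl]-3-(TBS-oxy)-2,2,5a,7-tetramethyldecahydro-1-benzoxepin-7-ol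
Conditions: LiAlH4, THF, 50 °C
Reagents that add atoms: none (hydride only)
Why: SN2 hydride opening at the epoxide CH2 gives the tertiary alcohol with equatorial OH and axial CH3.

**Step 19**
Reactants: 22
Product: 23 7-O-TES ether of 22
Conditions: TESOTf, 2,6-lutidine, CH2Cl2, −78 → 0 °C
Reagents that add atoms: TESOTf CC[Si](CC)(CC)OS(=O)(=O)C(F)(F)F
Why: Silylation of the tertiary alcohol ahead of organolithium formation.

**Step 20**
Reactants: 23
Product: 24 2-[(3S,5aS,6S,7S,9aS)-3-(TBS-oxy)-7-(TES-oxy)-2,2,5a,7-tetramethyldecahydro-1-benzoxepin-6-yl]ethanol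
Conditions: H2 (1 atm), 10 % Pd/C, EtOAc, rt
Reagents that add atoms: none
Why: Benzyl ether hydrogenolysis; there are no alkenes, and silyl ethers are stable in EtOAc.

**Step 21**
Reactants: 24
Product: 25 the corresponding primary iodide (6-(2-iodoethyl) compound)
Conditions: I2, PPh3, imidazole, CH2Cl2, 0 °C
Reagents that add atoms: iodine II
Why: Appel-type iodination of the only free (primary) alcohol.

## Union and endgame (Steps 22–24)

**Step 22**
Reactants: 25; 10
Product: 26 tertiary allylic alcohol from 1,2-addition of the left-half CH2CH2 unit to C1 of 10 (C1 epimers)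
Conditions: 25, t-BuLi (2.1 eq), Et2O, −78 °C; anhydrous CeCl3, THF, −78 °C; then 10
Reagents that add atoms: none beyond the two fragments
Why: Iodine–lithium exchange, transmetalation to cerium and 1,2-addition to the hindered enone carbonyl; the organocerium suppresses enolisation and conjugate addition, and the new carbinol centre is destroyed next.

**Step 23**
Reactants: 26
Product: 27 tris-silyl derivative of the target (3-O-TBS, 7-O-TES on the left; 8-O-TES on the right)
Conditions: PCC, NaOAc, 4 Å MS, CH2Cl2, rt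
Reagents that add atoms: none (the carbonyl O is the former hydroxyl O)
Why: Babler–Dauben oxidative transposition: the chromate ester undergoes a [3,3]-shift and oxidation to the 3-alkyl-2-methyl-enone; the ring-fusion centres are untouched.

**Step 24**
Reactants: 27
Product: 28 target
Conditions: HF·pyridine, THF/pyridine, 0 °C → rt
Reagents that add atoms: none
Why: Fluoride-mediated global desilylation under mildly acidic conditions that leave the enone and the tertiary alcohols intact.

## Compound list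

1 | 4,4-dimethylcyclohex-2-en-1-one | CC1(C)CCC(=O)C=C1 | starting material
2 | isoprene | CC(=C)C=C | starting material
3 | (4aR,8aS)-4,4,6-trimethyl-3,4,4a,5,8,8a-hexahydronaphthalen-1(2H)-one | O=C1CCC(C)(C)[C@@H]2CC(C)=CC[C@H]12 | intermediate
4 | (4aR,8aS)-5-hydroxy-4,4,6-trimethyl-3,4,4a,5,8,8a-hexahydronaphthalen-1(2H)-one | O=C1CCC(C)(C)[C@@H]2C(O)C(C)=CC[C@H]12 | intermediate
5 | (4aR,8aS)-4,4,6-trimethyl-3,4,4a,8a-tetrahydronaphthalene-1,5(2H,8H)-dione | O=C1CCC(C)(C)[C@@H]2C(=O)C(C)=CC[C@H]12 | intermediate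
6 | (4aS,8aR)-2,8,8-trimethyl-5-methylidene-4a,5,6,7,8,8a-hexahydronaphthalen-1(4H)-one | C=C1CCC(C)(C)[C@@H]2C(=O)C(C)=CC[C@H]12 | intermediate
7 | spiro-epoxide of 6 (O syn to ring-fusion H) | O=C1C(C)=CC[C@H]2[C@@H]1C(C)(C)CC[C@@]23CO3 | intermediate
8 | (4aS,5S,8aR)-2,5,8,8-tetramethyl-1,4,4a,5,6,7,8,8a-octahydronaphthalene-1,5-diol | OC1C(C)=CC[C@H]2[C@@H]1C(C)(C)CC[C@]2(C)O | intermediate
9 | (4aS,5S,8aR)-5-hydroxy-2,5,8,8-tetramethyl-4a,5,6,7,8,8a-hexahydronaphthalen-1(4H)-one | O=C1C(C)=CC[C@H]2[C@@H]1C(C)(C)CC[C@]2(C)O | intermediate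
10 | 5-O-TES ether of 9 | O=C1C(C)=CC[C@H]2[C@@H]1C(C)(C)CC[C@]2(C)O[Si](CC)(CC)CC | intermediate
11 | (E)-geranylacetone | CC(=O)CC/C=C(\C)CCC=C(C)C | starting material
12 | (5E,9S)-9,10-epoxy-6,10-dimethylundec-5-en-2-one | CC(=O)CC/C=C(\C)CC[C@@H]1OC1(C)C | intermediate
13 | (5S,6S,9S)-5,6:9,10-diepoxy-6,10-dimethylundecan-2-one | CC(=O)CC[C@@H]1O[C@@]1(C)CC[C@@H]1OC1(C)C | intermediate
14 | 2-(benzyloxy)acetaldehyde | O=CCOCc1ccccc1 | starting material
15 | (7S,8S,11S)-1-(benzyloxy)-7,8:11,12-diepoxy-2-hydroxy-8,12-dimethyltridecan-4-one | O=C(CC(O)COCc1ccccc1)CC[C@@H]1O[C@@]1(C)CC[C@@H]1OC1(C)C | intermediate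
16 | (2E,7S,8S,11S)-1-(benzyloxy)-7,8:11,12-diepoxy-8,12-dimethyltridec-2-en-4-one | O=C(/C=C/COCc1ccccc1)CC[C@@H]1O[C@@]1(C)CC[C@@H]1OC1(C)C | intermediate
17 | (3Z,7S,8S,11S)-1-(benzyloxy)-7,8:11,12-diepoxy-8,12-dimethyl-4-(triethylsilyloxy)tridec-3-ene | CC[Si](CC)(CC)O/C(=C\CCOCc1ccccc1)CC[C@@H]1O[C@@]1(C)CC[C@@H]1OC1(C)C | intermediate
18 | (3S,5aS,6S,9aS)-6-[2-(benzyloxy)ethyl]-3-hydroxy-2,2,5a-trimethyloctahydro-1-benzoxepin-7(2H)-one | O=C1CC[C@@H]2OC(C)(C)[C@@H](O)CC[C@@]2(C)[C@@H]1CCOCc1ccccc1 | intermediate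
19 | 3-O-TBS ether of 18 | O=C1CC[C@@H]2OC(C)(C)[C@@H](O[Si](C)(C)C(C)(C)C)CC[C@@]2(C)[C@@H]1CCOCc1ccccc1 | intermediate
20 | 7-methylidene compound, (3S,5aS,6R,9aS) | C=C1CC[C@@H]2OC(C)(C)[C@@H](O[Si](C)(C)C(C)(C)C)CC[C@@]2(C)[C@@H]1CCOCc1ccccc1 | intermediate
21 | 7-spiro-epoxide of 20 (O α, anti to 5a-Me) | C1O[C@]12CC[C@@H]3OC(C)(C)[C@@H](O[Si](C)(C)C(C)(C)C)CC[C@@]3(C)[C@@H]2CCOCc2ccccc2 | intermediate
22 | (3S,5aS,6S,7S,9aS)-6-[2-(benzyloxy)ethyl]-3-(TBS-oxy)-2,2,5a,7-tetramethyldecahydro-1-benzoxepin-7-ol | C[C@]1(O)CC[C@@H]2OC(C)(C)[C@@H](O[Si](C)(C)C(C)(C)C)CC[C@@]2(C)[C@@H]1CCOCc1ccccc1 | intermediate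
23 | 7-O-TES ether of 22 | C[C@]1(O[Si](CC)(CC)CC)CC[C@@H]2OC(C)(C)[C@@H](O[Si](C)(C)C(C)(C)C)CC[C@@]2(C)[C@@H]1CCOCc1ccccc1 | intermediate
24 | primary alcohol (debenzylated 23) | C[C@]1(O[Si](CC)(CC)CC)CC[C@@H]2OC(C)(C)[C@@H](O[Si](C)(C)C(C)(C)C)CC[C@@]2(C)[C@@H]1CCO | intermediate
25 | primary iodide | C[C@]1(O[Si](CC)(CC)CC)CC[C@@H]2OC(C)(C)[C@@H](O[Si](C)(C)C(C)(C)C)CC[C@@]2(C)[C@@H]1CCI | intermediate
26 | coupled tertiary allylic alcohol (carbinol epimers) | C[C@]1(O[Si](CC)(CC)CC)CC[C@@H]2OC(C)(C)[C@@H](O[Si](C)(C)C(C)(C)C)CC[C@@]2(C)[C@@H]1CCC1(O)C(C)=CC[C@H]2[C@@H]1C(C)(C)CC[C@]2(C)O[Si](CC)(CC)CC | intermediate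
27 | tris-silyl derivative of the target | CC1=C(CC[C@H]2[C@]3(C)CC[C@H](O[Si](C)(C)C(C)(C)C)C(C)(C)O[C@H]3CC[C@]2(C)O[Si](CC)(CC)CC)[C@@H]2[C@H](CC1=O)[C@@](C)(O[Si](CC)(CC)CC)CCC2(C)C | intermediate
28 | (4aR,8S,8aS)-4-{2-[(3S,5aS,6S,7S,9aS)-3,7-dihydroxy-2,2,5a,7-tetramethyldecahydro-1-benzoxepin-6-yl]ethyl}-8-hydroxy-3,5,5,8-tetramethyl-4a,5,6,7,8,8a-hexahydronaphthalen-2(1H)-one | CC1=C(CC[C@H]2[C@]3(C)CC[C@H](O)C(C)(C)O[C@H]3CC[C@]2(C)O)[C@@H]2[C@H](CC1=O)[C@@](C)(O)CCC2(C)C | target

## Totals and risks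

**Total steps:** 24 (right half 8, left half 13, union and endgame 3).
**Longest linear sequence:** 16 steps (Steps 9–24, from geranylacetone).

**Three steps most likely to fail, with fallbacks:**

- **Step 1 (asymmetric Diels–Alder).** The β-carbon of 1 is neopentyl, so rate and ee may be low, and the cis adduct can epimerise to trans. Fallback: drop the cycloaddition and build ring A by annulation instead. That means Cu–phosphoramidite (or Rh–diene) asymmetric conjugate addition of a vinyl nucleophile to 1 with enolate allylation, conversion of the vinyl group to an isopropenyl ketone, ring-closing metathesis to dione 5, and kinetic protonation to set the cis fusion.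
- **Step 2 (SeO2 allylic oxidation).** The C5 methylene is hindered, so methyl oxidation and over-oxidation may compete. Fallback: a transposition route on the C1 ketal. Hydroborate and oxidise the ring-A olefin to the C7 ketone, dehydrogenate to the 6-methyl-5-en-7-one, epoxidise with alkaline H2O2, and apply Wharton transposition to reach the same C5 allylic alcohol.
- **Step 14 (epoxide cascade).** Tetrahydropyran formation, epoxide rearrangement or enol-silane loss can compete with the oxepane/carbocycle sequence. Fallback: a stepwise route. Set C5a/C9a by ketoreductase desymmetrisation of a 2-methyl-2-(4-methylpent-3-enyl)cyclohexane-1,3-dione, Shi-epoxidise the side chain, close the oxepane by acid-mediated 7-endo hydroxy-epoxide opening, then elaborate the remaining ketone to the C6/C7 substituents.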